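(The readings were computed with made-up constants; noise was put on by code.)

The easy step first: I turn each fraction of free monomer left into an exponent, the logarithm of one over that fraction.

| flask | free monomer | transfer agent | initiator | remark | time |
|---|---|---|---|---|---|
| oak | 1.3 M | 0.013 M | 2.5 mM | run made earlier |  |
| alder | 1.3 M | 0.013 M | 4.4 mM | run made earlier |  |
| larch | 1.3 M | 0.013 M | 5.6 mM | run made earlier |  |
| eta | 1.3 M | 0.0130 M | 3.1 mM |  | 3.0 min |
| zeta | 1.3 M | 0.0130 M | 6.0 mM |  | 3.0 min |

- oak (time / s: monomer in chains / %): 12.0: 2.7; 30.0: 10.9; 60.0: 24.0; 90.0: 34.0; 120: 41.0
- alder (time / s: monomer in chains / %): 12.0: 5.4; 30.0: 18.2; 60.0: 38.2; 90.0: 51.3; 120: 60.6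
- larch (time / s: monomer in chains / %): 25.0: 17.5; 50.0: 38.3; 80.0: 55.2; 90.0: 59.9; 120: 69.0

(readings scatter by 0.3 percentage points)

- the average divides the monomer in chains by the number of chains begun, living and dead together
- the earlier runs do not show the number of chains; that part of a forecast is a guess

* which of the two ends with the longer chains by the average number of monomer units in a chain (chains begun, living or dead) ("neither" if they lie within 10 %) (eta / zeta / neither)
* average number of monomer units in a chain (chains begun, living or dead) at the end, eta
* average number of monomer units in a chain (chains begun, living or dead) at the end, zeta

At the last reading the exponent per initiator is 0.211 /mM in oak, 0.212 /mM in alder and 0.209 /mM in larch. So I scale the exponent with the initiator charged. But eta and zeta end at 3.0 min, and the runs stop at 120 s.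

I reckon from alder in two ways. First, I hold the mean step of its last interval, 0.212, for two more intervals. That gives 0.308 /mM. Second, the step before it was 0.238, so I shrink each new step by their ratio, 0.890. That gives 0.293 /mM, the exponent per initiator at the end.

The first way cheats, because it holds a step that the readings show falling. I keep the second, so monomer in chains ends at 59.6 % of the charge in eta and 82.7 % in zeta.

I read the falling step as growing ends stopping without handing on their growth. Then I take one chain at most per initiator, and the length has a floor: monomer in chains over initiator charged. Eta's floor is 250 and zeta's is 179. With equal shares of initiator beginning chains, eta stays longer, by a factor of 1.40. I say eta.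

The forecast says zeta, with 48 units in eta and 56 in zeta. We part on the count of chains, which it calls a guess: “If the transfer agent is fully used, chains are 13 mM plus initiator”.

The flask gives eta, with 469 units in eta and 347 in zeta.

    living end + transfer agent → dead chain (kL = 0.519 /M/s)
    free monomer + initiator → living end + monomer in chains (k = 0.0275 /M/s)
    initiator → spent initiator (k = 0.0305 /s)
    free monomer + living end → monomer in chains + living end, rate k4*[living end]*[free monomer] (k = 5.38 /M/s)

In eta, with free monomer at its charge, initiator has a half-life of 0.323 min by the step that begins chains, shorter than the 0.38 min of its step to spent initiator. At the end of eta, living end and dead chain together count half of the initiator charged, and the length stands at 1.88 times the floor, while zeta's stands at 1.94 times its floor.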